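**Plan**

1. Numbering as in germacranolides: carbocycle C1–C10, lactone C6–O–C12(=O)–C11(=C13)–C7, C14 (CH2OAc) on C10, C15 (CHO) on C4, ester on O8. Enabling feature: lactone carbon C7 lies between the oxygen-bearing C6 and C8, with C7–C11 anti to C8–O. This is the imprint of an anti opening of a cis-7,8-epoxide at C7 by the α-carbon of an acrylate carried on O6.
2. Retrosynthetic cuts, in order: O8–acyl; C7–C11 (lactone ring, C8–OH back to the epoxide, C13 kept from the acrylate); O6–acyl; C4=C5 (metathesis); C5–C6 (vinyl addition to a cis-epoxy aldehyde); epoxide oxygen; C10=C1 (Wittig); C2–C3 (Claisen).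
3. Forward: two fragments are joined by an E-selective Wittig reaction, the Z-allylic alcohol is epoxidized, vinyl is added, and the ten-membered ring closes by metathesis. The γ-lactone ring closes last among the rings, in one operation that also delivers the exocyclic methylene and frees O8. Esterification, PMB removal, oxidation and desilylation finish the route.
4. Stereochemistry: C7 and C8 from Sharpless epoxidation with D-(−)-tartrate; C6 from Felkin–Anh addition to the cis-epoxy aldehyde; the key step inverts C7 and keeps C6 and C8. C10=C1 comes from the stabilized Wittig reaction, C4=C5 from the ring-enforced metathesis.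

Key step: step 15

Step 1
Reactants: 1 2-methylidenepropane-1,3-diol
Product: 2 2-{[(4-methoxybenzyl)oxy]methyl}prop-2-en-1-ol
Conditions: NaH (1.0 equiv), THF, 0 °C; PMBCl, Bu4NI (cat.), 0 °C to rt
Reagents that add atoms: 4-methoxybenzyl chloride, COc1ccc(CCl)cc1
Why: Williamson etherification of the mono-sodium alkoxide of a symmetrical diol should give the mono-PMB ether, which masks the future C15 hydroxyl until the lactone is in place.

Step 2
Reactants: 2 2-{[(4-methoxybenzyl)oxy]methyl}prop-2-en-1-ol; 3 triethyl orthoacetate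
Product: 5 ethyl 4-{[(4-methoxybenzyl)oxy]methyl}pent-4-enoate, via ketene acetal 4 (not isolated)
Conditions: EtCO2H (cat.), 140 °C, EtOH distilled off
Reagents that add atoms: none
Why: Johnson–Claisen rearrangement of the mixed ketene acetal forms the C2–C3 bond and leaves the 1,1-disubstituted C4 methylene that later serves as the metathesis partner.

Step 3
Reactants: 6 (Z)-but-2-ene-1,4-diol
Product: 7 (2Z)-4-{[tert-butyl(dimethyl)silyl]oxy}but-2-en-1-ol
Conditions: NaH (1.0 equiv), THF, 0 °C; TBSCl, rt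
Reagents that add atoms: tert-butyldimethylsilyl chloride, C[Si](C)(Cl)C(C)(C)C
Why: Monosilylation of the symmetrical diol through its mono-sodium alkoxide (silyl ether formation) differentiates the two ends and carries the Z geometry of the future C7=C8 unit.

Step 4
Reactants: 7 (2Z)-4-{[tert-butyl(dimethyl)silyl]oxy}but-2-en-1-ol
Product: 8 {[(2Z)-4-bromobut-2-en-1-yl]oxy}(tert-butyl)dimethylsilane
Conditions: CBr4, PPh3, CH2Cl2, 0 °C
Reagents that add atoms: carbon tetrabromide, BrC(Br)(Br)Br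
Why: Appel bromination converts the primary allylic alcohol into the bromide under neutral conditions that should not isomerize the Z-alkene or touch the silyl ether.

Step 5
Reactants: 8 {[(2Z)-4-bromobut-2-en-1-yl]oxy}(tert-butyl)dimethylsilane; 9 ethyl (triphenyl-λ5-phosphanylidene)acetate
Product: 11 ethyl (4Z)-6-{[tert-butyl(dimethyl)silyl]oxy}-2-(triphenyl-λ5-phosphanylidene)hex-4-enoate, via phosphonium bromide 10 (not isolated)
Conditions: CHCl3, reflux; then aq. NaOH, CH2Cl2, 0 °C
Reagents that add atoms: none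
Why: C-alkylation of the stabilized ylide by the primary allylic bromide (SN2) followed by deprotonation of the phosphonium salt gives the α-substituted stabilized ylide that carries C6–C10 and C14.

Step 6
Reactants: 5 ethyl 4-{[(4-methoxybenzyl)oxy]methyl}pent-4-enoate; 11 ethyl (4Z)-6-{[tert-butyl(dimethyl)silyl]oxy}-2-(triphenyl-λ5-phosphanylidene)hex-4-enoate
Product: 13 ethyl (2E)-2-[(2Z)-4-{[tert-butyl(dimethyl)silyl]oxy}but-2-en-1-yl]-6-{[(4-methoxybenzyl)oxy]methyl}hepta-2,6-dienoate, via aldehyde 12 (not isolated)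
Conditions: iBu2AlH (1.05 equiv), CH2Cl2, −78 °C; MeOH; then 11, −78 °C to 40 °C
Reagents that add atoms: none
Why: Half-reduction of the ester with iBu2AlH and Wittig olefination of the aldehyde in the same flask should give the E-enoate (ester trans to C2), the usual outcome for α-branched stabilized ylides, which is the C10=C1 geometry of the target.

Step 7
Reactants: 13 ethyl (2E)-2-[(2Z)-4-{[tert-butyl(dimethyl)silyl]oxy}but-2-en-1-yl]-6-{[(4-methoxybenzyl)oxy]methyl}hepta-2,6-dienoate
Product: 14 ethyl (2E)-2-[(2Z)-4-hydroxybut-2-en-1-yl]-6-{[(4-methoxybenzyl)oxy]methyl}hepta-2,6-dienoate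
Conditions: HF·pyridine, pyridine, THF, 0 °C
Reagents that add atoms: none
Why: Fluoride-mediated desilylation frees the Z-allylic alcohol without affecting the ethyl ester, the PMB ether or the alkenes.

Step 8
Reactants: 14 ethyl (2E)-2-[(2Z)-4-hydroxybut-2-en-1-yl]-6-{[(4-methoxybenzyl)oxy]methyl}hepta-2,6-dienoate
Product: 15 ethyl (2E)-2-{[(2S,3R)-3-(hydroxymethyl)oxiran-2-yl]methyl}-6-{[(4-methoxybenzyl)oxy]methyl}hepta-2,6-dienoate
Conditions: Ti(OiPr)4 (cat.), D-(−)-diethyl tartrate, t-BuOOH, 4 Å MS, CH2Cl2, −20 °C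
Reagents that add atoms: tert-butyl hydroperoxide, CC(C)(C)OO
Why: Sharpless asymmetric epoxidation acts only on the allylic-alcohol alkene (the enoate and the allyl-ether methylene are not directed), and the D-(−)-tartrate complex delivers oxygen to the face that gives the cis-epoxide with C7 R and C8 S.

Step 9
Reactants: 15 ethyl (2E)-2-{[(2S,3R)-3-(hydroxymethyl)oxiran-2-yl]methyl}-6-{[(4-methoxybenzyl)oxy]methyl}hepta-2,6-dienoate
Product: 16 ethyl (2E)-2-{[(2S,3S)-3-formyloxiran-2-yl]methyl}-6-{[(4-methoxybenzyl)oxy]methyl}hepta-2,6-dienoate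
Conditions: Dess–Martin periodinane, pyridine, CH2Cl2, 0 °C
Reagents that add atoms: none
Why: Dess–Martin oxidation under buffered conditions gives the cis-epoxy aldehyde without opening the epoxide or epimerizing C7.

Step 10
Reactants: 16 ethyl (2E)-2-{[(2S,3S)-3-formyloxiran-2-yl]methyl}-6-{[(4-methoxybenzyl)oxy]methyl}hepta-2,6-dienoate; 17 vinylmagnesium bromide
Product: 18 ethyl (2E)-2-({(2S,3R)-3-[(1R)-1-hydroxyprop-2-en-1-yl]oxiran-2-yl}methyl)-6-{[(4-methoxybenzyl)oxy]methyl}hepta-2,6-dienoate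
Conditions: THF, −78 °C; then pH 7 buffer
Reagents that add atoms: none
Why: Grignard addition to the aldehyde (faster than to the hindered enoate at −78 °C) should follow the Felkin–Anh model, with the epoxide C–O bond anti to the incoming nucleophile, and so give the erythro carbinol with C6 R.

Step 11
Reactants: 18 ethyl (2E)-2-({(2S,3R)-3-[(1R)-1-hydroxyprop-2-en-1-yl]oxiran-2-yl}methyl)-6-{[(4-methoxybenzyl)oxy]methyl}hepta-2,6-dienoate
Product: 19 ethyl (1S,3E,7E,9R,10R)-9-hydroxy-7-{[(4-methoxybenzyl)oxy]methyl}-11-oxabicyclo[8.1.0]undeca-3,7-diene-3-carboxylate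
Conditions: second-generation Grubbs catalyst (H2IMes)(PCy3)Cl2Ru=CHPh (10 mol %), 1,4-benzoquinone (cat.), toluene (1 mM), 80 °C
Reagents that add atoms: none
Why: Ring-closing metathesis: the catalyst loads on the C5 vinyl group and can close only onto the C4 methylene because the trisubstituted C10=C1 enoate is inert, while the E-enoate and the cis-epoxide hold both chain ends on one side, so the ten-membered ring should form with the ring-cis C4=C5 geometry (CIP E) that the ring size enforces.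

Step 12
Reactants: 19 ethyl (1S,3E,7E,9R,10R)-9-hydroxy-7-{[(4-methoxybenzyl)oxy]methyl}-11-oxabicyclo[8.1.0]undeca-3,7-diene-3-carboxylate
Product: 20 (1R,2R,3E,7E,10S)-8-(hydroxymethyl)-4-{[(4-methoxybenzyl)oxy]methyl}-11-oxabicyclo[8.1.0]undeca-3,7-dien-2-ol
Conditions: iBu2AlH (3.5 equiv), CH2Cl2, −78 °C; aq. potassium sodium tartrate
Reagents that add atoms: none
Why: 1,2-Reduction of the enoate with iBu2AlH at low temperature gives the C14 allylic alcohol and should leave the epoxide and the PMB ether intact.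

Step 13
Reactants: 20 (1R,2R,3E,7E,10S)-8-(hydroxymethyl)-4-{[(4-methoxybenzyl)oxy]methyl}-11-oxabicyclo[8.1.0]undeca-3,7-dien-2-ol
Product: 21 [(1S,3E,7E,9R,10R)-9-hydroxy-7-{[(4-methoxybenzyl)oxy]methyl}-11-oxabicyclo[8.1.0]undeca-3,7-dien-3-yl]methyl acetate
Conditions: AcCl (1.05 equiv), 2,4,6-collidine, CH2Cl2, −78 °C
Reagents that add atoms: acetyl chloride, CC(=O)Cl
Why: Acylation with acetyl chloride and a hindered pyridine base at low temperature is selective for the primary allylic C14 hydroxyl over the hindered secondary C6 hydroxyl and installs the acetate of the target.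

Step 14
Reactants: 21 [(1S,3E,7E,9R,10R)-9-hydroxy-7-{[(4-methoxybenzyl)oxy]methyl}-11-oxabicyclo[8.1.0]undeca-3,7-dien-3-yl]methyl acetate; 22 prop-2-enoyl chloride
Product: 23 (1S,2R,3E,7E,10S)-8-(acetoxymethyl)-4-{[(4-methoxybenzyl)oxy]methyl}-11-oxabicyclo[8.1.0]undeca-3,7-dien-2-yl prop-2-enoate
Conditions: iPr2NEt, CH2Cl2, −20 °C
Reagents that add atoms: none
Why: O-Acylation of the C6 hydroxyl with retention places the three-atom O6–C12–C11 tether and the future C13 methylene next to the epoxide.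

Step 15
Reactants: 23 (1S,2R,3E,7E,10S)-8-(acetoxymethyl)-4-{[(4-methoxybenzyl)oxy]methyl}-11-oxabicyclo[8.1.0]undeca-3,7-dien-2-yl prop-2-enoate
Product: 26 [(3aR,4S,6E,10E,11aR)-4-hydroxy-10-{[(4-methoxybenzyl)oxy]methyl}-3-methylidene-2-oxo-2,3,3a,4,5,8,9,11a-octahydrocyclodeca[b]furan-6-yl]methyl acetate, via phosphonium enolate 24 (not isolated), via phosphonium alkoxide 25 (not isolated)
Conditions: PMe3 (0.5 equiv), t-BuOH, rt
Reagents that add atoms: none
Why: Proposed new method: PMe3 adds reversibly to C13 of the acrylate to give the β-phosphonio ester enolate 24, whose α-carbon C11 opens the hydrogen-bonded cis-epoxide at C7 from the face anti to the C7–O bond; the alkoxide 25 then removes H11 and PMe3 is expelled (E1cB), so the exocyclic C11=C13 alkene and the free C8 hydroxyl appear together and the phosphine is returned. The closest known reaction type is the phosphine-mediated intramolecular Morita–Baylis–Hillman alkylation of enones by tethered epoxides or alkyl halides, which gives five- and six-membered carbocycles; here the acceptor is an acrylate ester whose ester oxygen is part of the tether, which has not been shown, and the mechanistic cost is the s-trans ester conformer that closure requires. The γ-lactone closes in the 5-exo-tet mode at C7, preferred over 6-endo attack at C8 because the short O6–C12–C11 tether reaches the backside of C7 without strain. C7 is set by SN2 inversion and C8 keeps the epoxide configuration, so the cis-epoxide syn to O6 becomes the trans-fused lactone with C7–C11 anti to C8–O, while C6 is untouched. The step needs chemoselectivity for the acrylate and the epoxide, which is secured because C15 is still a PMB ether and C14 an unactivated allylic acetate, so no other conjugate acceptor or electrophile is present, and tert-butanol both activates the epoxide and buffers the alkoxide.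

Step 16
Reactants: 27 ethyl 2-(hydroxymethyl)prop-2-enoate
Product: 28 ethyl 2-({[tert-butyl(dimethyl)silyl]oxy}methyl)prop-2-enoate
Conditions: TBSCl, imidazole, DMF, rt
Reagents that add atoms: tert-butyldimethylsilyl chloride, C[Si](C)(Cl)C(C)(C)C
Why: Silyl ether formation protects the primary hydroxyl of the side-chain building block so that it cannot compete in the later esterification.

Step 17
Reactants: 28 ethyl 2-({[tert-butyl(dimethyl)silyl]oxy}methyl)prop-2-enoate
Product: 29 2-({[tert-butyl(dimethyl)silyl]oxy}methyl)prop-2-enoic acid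
Conditions: LiOH, THF/H2O, 0 °C; then aq. HCl to pH 3
Reagents that add atoms: lithium hydroxide, [Li+].[OH-]
Why: Saponification of the ethyl ester at low temperature gives the acid while the primary TBS ether survives.

Step 18
Reactants: 26 [(3aR,4S,6E,10E,11aR)-4-hydroxy-10-{[(4-methoxybenzyl)oxy]methyl}-3-methylidene-2-oxo-2,3,3a,4,5,8,9,11a-octahydrocyclodeca[b]furan-6-yl]methyl acetate; 29 2-({[tert-butyl(dimethyl)silyl]oxy}methyl)prop-2-enoic acid
Product: 30 (3aR,4S,6E,10E,11aR)-6-(acetoxymethyl)-10-{[(4-methoxybenzyl)oxy]methyl}-3-methylidene-2-oxo-2,3,3a,4,5,8,9,11a-octahydrocyclodeca[b]furan-4-yl 2-({[tert-butyl(dimethyl)silyl]oxy}methyl)prop-2-enoate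
Conditions: DCC, DMAP (cat.), CH2Cl2, 0 °C to rt
Reagents that add atoms: none
Why: Steglich esterification acylates the only free hydroxyl (C8) with retention of configuration under conditions mild enough for the α-methylene lactone.

Step 19
Reactants: 30 (3aR,4S,6E,10E,11aR)-6-(acetoxymethyl)-10-{[(4-methoxybenzyl)oxy]methyl}-3-methylidene-2-oxo-2,3,3a,4,5,8,9,11a-octahydrocyclodeca[b]furan-4-yl 2-({[tert-butyl(dimethyl)silyl]oxy}methyl)prop-2-enoate
Product: 31 (3aR,4S,6E,10E,11aR)-6-(acetoxymethyl)-10-(hydroxymethyl)-3-methylidene-2-oxo-2,3,3a,4,5,8,9,11a-octahydrocyclodeca[b]furan-4-yl 2-({[tert-butyl(dimethyl)silyl]oxy}methyl)prop-2-enoate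
Conditions: DDQ, CH2Cl2/pH 7 buffer, 0 °C
Reagents that add atoms: none
Why: Oxidative PMB cleavage with DDQ frees the C15 allylic alcohol and leaves the silyl ether, the acetate and both acrylate units untouched.

Step 20
Reactants: 31 (3aR,4S,6E,10E,11aR)-6-(acetoxymethyl)-10-(hydroxymethyl)-3-methylidene-2-oxo-2,3,3a,4,5,8,9,11a-octahydrocyclodeca[b]furan-4-yl 2-({[tert-butyl(dimethyl)silyl]oxy}methyl)prop-2-enoate
Product: 32 (3aR,4S,6E,10E,11aR)-6-(acetoxymethyl)-10-formyl-3-methylidene-2-oxo-2,3,3a,4,5,8,9,11a-octahydrocyclodeca[b]furan-4-yl 2-({[tert-butyl(dimethyl)silyl]oxy}methyl)prop-2-enoate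
Conditions: MnO2, CH2Cl2, rt
Reagents that add atoms: none
Why: MnO2 oxidation of the only free (allylic) alcohol gives the enal without isomerizing the C4=C5 alkene, whose geometry is held by the ring.

Step 21
Reactants: 32 (3aR,4S,6E,10E,11aR)-6-(acetoxymethyl)-10-formyl-3-methylidene-2-oxo-2,3,3a,4,5,8,9,11a-octahydrocyclodeca[b]furan-4-yl 2-({[tert-butyl(dimethyl)silyl]oxy}methyl)prop-2-enoate
Product: 33 (3aR,4S,6E,10E,11aR)-6-(acetoxymethyl)-10-formyl-3-methylidene-2-oxo-2,3,3a,4,5,8,9,11a-octahydrocyclodeca[b]furan-4-yl 2-(hydroxymethyl)prop-2-enoate (CNP0198933.2)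
Conditions: HF·pyridine, THF, 0 °C
Reagents that add atoms: none
Why: Mildly acidic fluoride desilylation removes the last protecting group without touching the acetate, the enal or the two Michael acceptors.

**Compound list**

1 | 2-methylidenepropane-1,3-diol | C=C(CO)CO | starting material
2 | 2-{[(4-methoxybenzyl)oxy]methyl}prop-2-en-1-ol | C=C(CO)COCc1ccc(OC)cc1 | intermediate
3 | triethyl orthoacetate | CC(OCC)(OCC)OCC | starting material
4 | mixed ketene acetal, 1-ethoxyethenyl 2-{[(4-methoxybenzyl)oxy]methyl}prop-2-en-1-yl ether | C=C(OCC)OCC(=C)COCc1ccc(OC)cc1 | intermediate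
5 | ethyl 4-{[(4-methoxybenzyl)oxy]methyl}pent-4-enoate | CCOC(=O)CCC(=C)COCc1ccc(OC)cc1 | intermediate
6 | (Z)-but-2-ene-1,4-diol | OC/C=C\CO | starting material
7 | (2Z)-4-{[tert-butyl(dimethyl)silyl]oxy}but-2-en-1-ol | OC/C=C\CO[Si](C)(C)C(C)(C)C | intermediate
8 | {[(2Z)-4-bromobut-2-en-1-yl]oxy}(tert-butyl)dimethylsilane | BrC/C=C\CO[Si](C)(C)C(C)(C)C | intermediate
9 | ethyl (triphenyl-λ5-phosphanylidene)acetate | CCOC(=O)C=P(c1ccccc1)(c1ccccc1)c1ccccc1 | starting material
10 | [(4Z)-6-{[tert-butyl(dimethyl)silyl]oxy}-1-ethoxy-1-oxohex-4-en-2-yl]triphenylphosphonium bromide | CCOC(=O)C(C/C=C\CO[Si](C)(C)C(C)(C)C)[P+](c1ccccc1)(c1ccccc1)c1ccccc1.[Br-] | intermediate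
11 | ethyl (4Z)-6-{[tert-butyl(dimethyl)silyl]oxy}-2-(triphenyl-λ5-phosphanylidene)hex-4-enoate | CCOC(=O)C(C/C=C\CO[Si](C)(C)C(C)(C)C)=P(c1ccccc1)(c1ccccc1)c1ccccc1 | intermediate
12 | 4-{[(4-methoxybenzyl)oxy]methyl}pent-4-enal | O=CCCC(=C)COCc1ccc(OC)cc1 | intermediate
13 | ethyl (2E)-2-[(2Z)-4-{[tert-butyl(dimethyl)silyl]oxy}but-2-en-1-yl]-6-{[(4-methoxybenzyl)oxy]methyl}hepta-2,6-dienoate | CCOC(=O)/C(C/C=C\CO[Si](C)(C)C(C)(C)C)=C/CCC(=C)COCc1ccc(OC)cc1 | intermediate
14 | ethyl (2E)-2-[(2Z)-4-hydroxybut-2-en-1-yl]-6-{[(4-methoxybenzyl)oxy]methyl}hepta-2,6-dienoate | CCOC(=O)/C(C/C=C\CO)=C/CCC(=C)COCc1ccc(OC)cc1 | intermediate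
15 | ethyl (2E)-2-{[(2S,3R)-3-(hydroxymethyl)oxiran-2-yl]methyl}-6-{[(4-methoxybenzyl)oxy]methyl}hepta-2,6-dienoate | CCOC(=O)/C(C[C@@H]1O[C@@H]1CO)=C/CCC(=C)COCc1ccc(OC)cc1 | intermediate
16 | ethyl (2E)-2-{[(2S,3S)-3-formyloxiran-2-yl]methyl}-6-{[(4-methoxybenzyl)oxy]methyl}hepta-2,6-dienoate | CCOC(=O)/C(C[C@@H]1O[C@@H]1C=O)=C/CCC(=C)COCc1ccc(OC)cc1 | intermediate
17 | vinylmagnesium bromide (CH2=CHMgBr) | C=C[Mg]Br | starting material
18 | ethyl (2E)-2-({(2S,3R)-3-[(1R)-1-hydroxyprop-2-en-1-yl]oxiran-2-yl}methyl)-6-{[(4-methoxybenzyl)oxy]methyl}hepta-2,6-dienoate | CCOC(=O)/C(C[C@@H]1O[C@@H]1[C@H](O)C=C)=C/CCC(=C)COCc1ccc(OC)cc1 | intermediate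
19 | ethyl (1S,3E,7E,9R,10R)-9-hydroxy-7-{[(4-methoxybenzyl)oxy]methyl}-11-oxabicyclo[8.1.0]undeca-3,7-diene-3-carboxylate | CCOC(=O)/C1=C/CC/C(COCc2ccc(OC)cc2)=C\[C@@H](O)[C@H]2O[C@H]2C1 | intermediate
20 | (1R,2R,3E,7E,10S)-8-(hydroxymethyl)-4-{[(4-methoxybenzyl)oxy]methyl}-11-oxabicyclo[8.1.0]undeca-3,7-dien-2-ol | OC/C1=C/CC/C(COCc2ccc(OC)cc2)=C\[C@@H](O)[C@H]2O[C@H]2C1 | intermediate
21 | [(1S,3E,7E,9R,10R)-9-hydroxy-7-{[(4-methoxybenzyl)oxy]methyl}-11-oxabicyclo[8.1.0]undeca-3,7-dien-3-yl]methyl acetate | CC(=O)OC/C1=C/CC/C(COCc2ccc(OC)cc2)=C\[C@@H](O)[C@H]2O[C@H]2C1 | intermediate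
22 | prop-2-enoyl chloride (acryloyl chloride) | C=CC(=O)Cl | starting material
23 | (1S,2R,3E,7E,10S)-8-(acetoxymethyl)-4-{[(4-methoxybenzyl)oxy]methyl}-11-oxabicyclo[8.1.0]undeca-3,7-dien-2-yl prop-2-enoate | CC(=O)OC/C1=C/CC/C(COCc2ccc(OC)cc2)=C\[C@@H](OC(=O)C=C)[C@H]2O[C@H]2C1 | intermediate
24 | zwitterion from 23 and PMe3: ester enolate on O6 carrying CH2PMe3+ at the former C13, ring and epoxide as in 23 | CC(=O)OC/C1=C/CC/C(COCc2ccc(OC)cc2)=C\[C@@H](OC([O-])=CC[P+](C)(C)C)[C@H]2O[C@H]2C1 | intermediate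
25 | zwitterion after ring closure: trans-fused γ-lactone with CH2PMe3+ on C11 and the C8 alkoxide, C11 configuration open | CC(=O)OC/C1=C/CC/C(COCc2ccc(OC)cc2)=C\[C@H]2OC(=O)C(C[P+](C)(C)C)[C@@H]2[C@@H]([O-])C1 | intermediate
26 | [(3aR,4S,6E,10E,11aR)-4-hydroxy-10-{[(4-methoxybenzyl)oxy]methyl}-3-methylidene-2-oxo-2,3,3a,4,5,8,9,11a-octahydrocyclodeca[b]furan-6-yl]methyl acetate | CC(=O)OC/C1=C/CC/C(COCc2ccc(OC)cc2)=C\[C@H]2OC(=O)C(=C)[C@@H]2[C@@H](O)C1 | intermediate
27 | ethyl 2-(hydroxymethyl)prop-2-enoate | C=C(CO)C(=O)OCC | starting material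
28 | ethyl 2-({[tert-butyl(dimethyl)silyl]oxy}methyl)prop-2-enoate | C=C(CO[Si](C)(C)C(C)(C)C)C(=O)OCC | intermediate
29 | 2-({[tert-butyl(dimethyl)silyl]oxy}methyl)prop-2-enoic acid | C=C(CO[Si](C)(C)C(C)(C)C)C(=O)O | intermediate
30 | (3aR,4S,6E,10E,11aR)-6-(acetoxymethyl)-10-{[(4-methoxybenzyl)oxy]methyl}-3-methylidene-2-oxo-2,3,3a,4,5,8,9,11a-octahydrocyclodeca[b]furan-4-yl 2-({[tert-butyl(dimethyl)silyl]oxy}methyl)prop-2-enoate | CC(=O)OC/C1=C/CC/C(COCc2ccc(OC)cc2)=C\[C@H]2OC(=O)C(=C)[C@@H]2[C@@H](OC(=O)C(=C)CO[Si](C)(C)C(C)(C)C)C1 | intermediate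
31 | (3aR,4S,6E,10E,11aR)-6-(acetoxymethyl)-10-(hydroxymethyl)-3-methylidene-2-oxo-2,3,3a,4,5,8,9,11a-octahydrocyclodeca[b]furan-4-yl 2-({[tert-butyl(dimethyl)silyl]oxy}methyl)prop-2-enoate | CC(=O)OC/C1=C/CC/C(CO)=C\[C@H]2OC(=O)C(=C)[C@@H]2[C@@H](OC(=O)C(=C)CO[Si](C)(C)C(C)(C)C)C1 | intermediate
32 | (3aR,4S,6E,10E,11aR)-6-(acetoxymethyl)-10-formyl-3-methylidene-2-oxo-2,3,3a,4,5,8,9,11a-octahydrocyclodeca[b]furan-4-yl 2-({[tert-butyl(dimethyl)silyl]oxy}methyl)prop-2-enoate | CC(=O)OC/C1=C/CC/C(C=O)=C\[C@H]2OC(=O)C(=C)[C@@H]2[C@@H](OC(=O)C(=C)CO[Si](C)(C)C(C)(C)C)C1 | intermediate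
33 | (3aR,4S,6E,10E,11aR)-6-(acetoxymethyl)-10-formyl-3-methylidene-2-oxo-2,3,3a,4,5,8,9,11a-octahydrocyclodeca[b]furan-4-yl 2-(hydroxymethyl)prop-2-enoate | CC(=O)OC/C1=C/CC/C(C=O)=C\[C@H]2OC(=O)C(=C)[C@@H]2[C@@H](OC(=O)C(=C)CO)C1 | target

**Step count and risks**

Total: 21 steps. Longest linear sequence: 17 steps (steps 3–5, 6–15 and 18–21).

Steps most likely to fail:

1. Step 15 (key step). The zwitterion from an acrylate ester may form too sparingly, or may not reach the s-trans ester conformation needed for closure, so that phosphine-induced oligomerization of the acrylate outruns the epoxide opening. The fallback uses known reaction types (Steglich esterification, alkylation of a phosphonate-stabilized carbanion by an epoxide, Horner–Wadsworth–Emmons methylenation). It sets out from 21, which would be esterified with diethylphosphonoacetic acid (DCC, DMAP) to the phosphonoacetate ester F1. KN(SiMe3)2 (THF, −78 to 0 °C) would generate the stabilized carbanion, which opens the epoxide at C7 in the same 5-exo, anti sense to give the α-phosphono lactone F2, held as its potassium enolate after proton transfer to the C8 alkoxide. Paraformaldehyde added to the same flask would then convert F2 to 26, where the route is rejoined.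

2. Step 11. Intermolecular metathesis (oligomerization) may outrun closure of the ten-membered ring onto the hindered 1,1-disubstituted alkene. The fallback postpones ring closure until the lactone is in place, so that the trans-disubstituted five-membered ring holds C5 and C8 in the geometry of the product. It sets out from 18: iBu2AlH would reduce the ester to the open-chain diol F3, AcCl with collidine would give the primary acetate F4, and acryloyl chloride would give the acrylate F5. PMe3 in t-BuOH (the chemistry of step 15, or of its fallback) would give the open-chain α-methylene lactone F6. Ring-closing metathesis of F6 with the same catalyst would then give 26 directly. The lactone methylene cannot compete, since closure onto C13 would need a four-membered ring. The side path to watch is closure at the now electron-rich C10, which is disfavored because the bond would have to form at a fully substituted alkene carbon.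

3. Step 10. Facial selectivity in the Grignard addition may be poor, giving much of the C6 epimer. The fallback replaces C–C bond formation under Felkin–Anh control by a chelation-controlled hydride delivery. It sets out from 18 as the epimeric mixture, which would be oxidized with Dess–Martin periodinane to the cis-epoxy vinyl ketone F7. Reduction with Zn(BH4)2 (Et2O, −20 °C), in which zinc bridges the carbonyl and epoxide oxygens and hydride enters from the open face, is the known erythro-selective reduction of α,β-epoxy ketones and would return 18.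

**Further compounds**

F1 | step 15 | (1S,2R,3E,7E,10S)-8-(acetoxymethyl)-4-{[(4-methoxybenzyl)oxy]methyl}-11-oxabicyclo[8.1.0]undeca-3,7-dien-2-yl (diethoxyphosphoryl)acetate | CC(=O)OC/C1=C/CC/C(COCc2ccc(OC)cc2)=C\[C@@H](OC(=O)CP(=O)(OCC)OCC)[C@H]2O[C@H]2C1
F2 | step 15 | [(3aR,4S,6E,10E,11aR)-3-(diethoxyphosphoryl)-4-hydroxy-10-{[(4-methoxybenzyl)oxy]methyl}-2-oxo-2,3,3a,4,5,8,9,11a-octahydrocyclodeca[b]furan-6-yl]methyl acetate (C3 epimers) | CC(=O)OC/C1=C/CC/C(COCc2ccc(OC)cc2)=C\[C@H]2OC(=O)C(P(=O)(OCC)OCC)[C@@H]2[C@@H](O)C1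
F3 | step 11 | (2E)-2-({(2S,3R)-3-[(1R)-1-hydroxyprop-2-en-1-yl]oxiran-2-yl}methyl)-6-{[(4-methoxybenzyl)oxy]methyl}hepta-2,6-dien-1-ol | OC/C(C[C@@H]1O[C@@H]1[C@H](O)C=C)=C/CCC(=C)COCc1ccc(OC)cc1
F4 | step 11 | (2E)-2-({(2S,3R)-3-[(1R)-1-hydroxyprop-2-en-1-yl]oxiran-2-yl}methyl)-6-{[(4-methoxybenzyl)oxy]methyl}hepta-2,6-dien-1-yl acetate | CC(=O)OC/C(C[C@@H]1O[C@@H]1[C@H](O)C=C)=C/CCC(=C)COCc1ccc(OC)cc1
F5 | step 11 | (1R)-1-[(2S,3S)-3-{(2E)-2-(acetoxymethyl)-6-{[(4-methoxybenzyl)oxy]methyl}hepta-2,6-dien-1-yl}oxiran-2-yl]prop-2-en-1-yl prop-2-enoate | CC(=O)OC/C(C[C@@H]1O[C@@H]1[C@H](OC(=O)C=C)C=C)=C/CCC(=C)COCc1ccc(OC)cc1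
F6 | step 11 | (2E)-2-{(2S)-2-[(2R,3R)-2-ethenyl-4-methylidene-5-oxooxolan-3-yl]-2-hydroxyethyl}-6-{[(4-methoxybenzyl)oxy]methyl}hepta-2,6-dien-1-yl acetate | CC(=O)OC/C(C[C@H](O)[C@H]1C(=C)C(=O)O[C@@H]1C=C)=C/CCC(=C)COCc1ccc(OC)cc1
F7 | step 10 | ethyl (2E)-2-{[(2S,3S)-3-(prop-2-enoyl)oxiran-2-yl]methyl}-6-{[(4-methoxybenzyl)oxy]methyl}hepta-2,6-dienoate | CCOC(=O)/C(C[C@@H]1O[C@@H]1C(=O)C=C)=C/CCC(=C)COCc1ccc(OC)cc1
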